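The oak run, charged with 35 µM of initiator, has 2.9 % of its monomer in chains at 5.00 min, and the elm run, with 240 µM, has 8.7 %.

| setting | oak | maple | elm | summer | dawn | winter | spring |
|---|---|---|---|---|---|---|---|
| free monomer | 0.018 M | 0.018 M | 0.018 M | 0.018 M | 0.018 M | 0.018 M | 0.018 M |
| initiator | 35 µM | 80 µM | 240 µM | 30 µM | 95 µM | 50 µM | 200 µM |
| remark | run made earlier | run made earlier | run made earlier |  |  |  |  |
| time |  |  |  | 1.0 h | 1.0 h | 1.0 h | 1.0 h |

| run | time / min | monomer in chains / % | free monomer / % |
|---|---|---|---|
| oak | 5.00 | 2.9 | 82.4 |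
| oak | 10.0 | 6.6 | 73.8 |
| oak | 15.0 | 8.5 | 70.0 |
| oak | 30.0 | 13.7 | 60.7 |
| oak | 60.0 | 20.5 | 51.8 |
| maple | 5.00 | 5.0 | 81.0 |
| maple | 15.0 | 12.2 | 66.1 |
| maple | 30.0 | 20.1 | 55.4 |
| maple | 40.0 | 23.2 | 50.5 |
| maple | 60.0 | 29.7 | 43.2 |
| elm | 5.00 | 8.7 | 77.7 |
| elm | 15.0 | 19.7 | 57.5 |
| elm | 30.0 | 29.8 | 44.0 |
| elm | 40.0 | 35.2 | 39.2 |
| elm | 60.0 | 41.2 | 28.4 |

(each reading ± 0.5 percentage points)



* the flasks by amount of monomer in chains, in percent of the free monomer charged, highest first, at 1.0 h (summer / dawn / winter / spring)
* the same order at 12 min (summer / dawn / winter / spring)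
* the amount of monomer in chains, in percent of the free monomer charged of the flask you put first, at 1.0 h
* the amount of monomer in chains, in percent of the free monomer charged of the flask you put last, at 1.0 h

In those first minutes something else happens. The share that is neither free monomer nor in chains already stands at 14.7 % in oak and 13.6 % in elm, though their initiator charges differ by a factor of 6.86. In the middle of the run, at 30.0 min, oak, maple and elm hold 13.7 %, 20.1 % and 29.8 % in chains. Their order follows initiator at every shared reading time, so the same order is expected for the new flasks at both 12 min and 1.0 h.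

By the end, at 60.0 min, elm has 28.4 % of its free monomer left against 51.8 % in oak, and its chains stand at 41.2 % against 20.5 %, a factor of 2.01 for that factor of 6.86 in initiator. Multiplying the initiator buys a steady step, not a proportional amount. The reckoning here takes that step from the two outer runs:

gain = (elm − oak) / ln(elm charge / oak charge) = 11 percentage points

This gain per e-fold is the rise in monomer in chains at 1.0 h for each factor of e in the initiator charge. Maple tests it: the gain gives 29.4 %, and the reading is 29.7 %, good to 0.5 points. Counted from oak, it gives:

spring: 39.2 %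
summer: 18.8 %

The forecast, which calls the end values “almost linear in ln I”, has its own figures: spring > dawn > winter > summer at 1.0 h, spring > dawn > winter > summer at 12 min, 39.3 % for the first flask and 18.9 % for the last.

The flasks give spring > dawn > winter > summer at 1.0 h and spring > dawn > winter > summer at 12 min, with spring at 39.2 % and summer at 19.8 %.

    initiator → 2 initiating radical (k = 9.80 × 10⁻⁶ s⁻¹)
    free monomer + initiating radical → growing radical + monomer in chains (k = 3.80 × 10⁶ L mol⁻¹ s⁻¹)
    free monomer + growing radical → monomer in chains + growing radical, rate k3*[growing radical]*[free monomer] (k = 37000 L mol⁻¹ s⁻¹)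
    2 growing radical → dead chain (k = 2.80 × 10⁷ L mol⁻¹ s⁻¹)
    free monomer ⇌ dormant form (K = 0.340, k = 7.20 × 10⁻⁴ s⁻¹)
    monomer in chains ⇌ isomer of the product (K = 1.00, k = 2.60 × 10⁻⁴ s⁻¹)

Between summer and spring the flasks show a gain of 10 points per e-fold, against the 11 points from oak and elm. On dawn the carried gain gives 31.2 %, and the flask holds 30.8 %. At 1.0 h spring has 6.67 times the initiator charge of summer but 2.58 times its growing radical. Part of what holds summer at 19.8 % in chains is the pairing of growing radicals into dead chain, acting together with the time given: with that step taken away, summer ends at 59.3 %, and with the step kept but the flask left until 10.0 h, it holds 47.8 %.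

The data stem from a simulated flask on assumed constants.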